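**Assumption (one line):** the SMILES is read literally – (Z)-butylidene in the butenolide half, (E)-butylidene in the saturated-lactone half, and on the cyclobutane H-6, H-7, C-1' and C-3' lie on one face ("lactone face") while C-5, C-7a, C-4' and C-7' lie on the other ("carbocycle face").

**Labels:** C-1…C-7a = butenolide half, C-1'…C-7a' = saturated-lactone half (phthalide numbering); C-8/C-8' = ylidene carbons; cyclobutane = C-6, C-7, C-3a', C-7a'.

## Retrosynthetic overview

1. Target 35 ⇐ Negishi propylation of an (E)-iodomethylene lactone ⇐ iodolactonisation of a cis alkynyl acid; the (Z)-butylidene butenolide ⇐ AgNO3-catalysed 5-exo lactonisation of an enynoic acid (Sonogashira of pent-1-yne with a β-keto ester enol triflate).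
2. Ring B ⇐ intramolecular alkylation of the lactone enolate by the chain on C-7a' (cis closure is forced); C-6'=C-7' ⇐ C-7' ketone via enol triflate reduction.
3. Ring A ⇐ Michael addition of tert-butyl acetoacetate to a cyclobutene carbaldehyde, then aldol condensation; C-7–C-7a is the fragment-joining bond.
4. Cyclobutane ⇐ [2+2] photocycloaddition of a 4-substituted butenolide with 1,1-diethoxyethene; butenolide ⇐ furan-3-carbaldehyde (asymmetric allylation, singlet-oxygen oxidation).
5. Ring order: γ-lactone → cyclobutane → ring A → ring B → butenolide of half A → (E)-enol lactone of half B.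

## Route

Step 1
Reactants: 1 furan-3-carbaldehyde
Product: 2 (R)-1-(furan-3-yl)but-3-en-1-ol
Conditions: allylB(pin), (R)-TRIP phosphoric acid (5 mol %), PhMe, −30 °C
Reagents that add atoms: allylboronic acid pinacol ester C=CCB1OC(C)(C)C(C)(C)O1
Why: Chiral-phosphoric-acid-catalysed carbonyl allylboration through a closed chair transition state gives the homoallylic alcohol in high ee (sense assumed as for aryl aldehydes); this carbinol (future C-7') only serves as the handle for separating the photoadducts in step 7 and is erased in step 16.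

Step 2
Reactants: 2 (R)-1-(furan-3-yl)but-3-en-1-ol
Product: 3 (R)-tert-butyl{[1-(furan-3-yl)but-3-en-1-yl]oxy}dimethylsilane
Conditions: TBSCl, imidazole, DMF, rt
Reagents that add atoms: tert-butyldimethylsilyl chloride CC(C)(C)[Si](C)(C)Cl
Why: Standard silylation; the TBS ether survives the bases, the photolysis and the Pd steps that follow.

Step 3
Reactants: 3 (R)-tert-butyl{[1-(furan-3-yl)but-3-en-1-yl]oxy}dimethylsilane
Product: 5 (R)-4-[(tert-butyldimethylsilyl)oxy]-4-(furan-3-yl)butan-1-ol, via alkylborane 4 (not isolated)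
Conditions: 9-BBN, THF, 0 °C to rt; then NaOH, H2O2, 0 °C
Reagents that add atoms: hydrogen peroxide OO
Why: Anti-Markovnikov hydroboration–oxidation of the terminal alkene (the furan is inert to 9-BBN) removes the alkene, which would otherwise cycloadd intramolecularly in step 7, and provides C-4' as a primary carbinol.

Step 4
Reactants: 5 (R)-4-[(tert-butyldimethylsilyl)oxy]-4-(furan-3-yl)butan-1-ol
Product: 6 (R)-tert-butyl{[4-chloro-1-(furan-3-yl)butyl]oxy}dimethylsilane
Conditions: PPh3, CCl4, CH2Cl2, 40 °C
Reagents that add atoms: carbon tetrachloride ClC(Cl)(Cl)Cl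
Why: Appel chlorination of the primary alcohol gives a chloride that is inert to light, KN(SiMe3)2 at −78 °C and Pd until it is activated in step 12.

Step 5
Reactants: 6 (R)-tert-butyl{[4-chloro-1-(furan-3-yl)butyl]oxy}dimethylsilane
Product: 8 4-{(R)-4-chloro-1-[(tert-butyldimethylsilyl)oxy]butyl}-5-hydroxyfuran-2(5H)-one, via furan endoperoxide 7 (not isolated)
Conditions: O2, hν (visible), tetraphenylporphyrin (cat.), i-Pr2NEt, CH2Cl2, −78 °C
Reagents that add atoms: dioxygen O=O
Why: Singlet-oxygen [4+2] addition to the 3-substituted furan followed by amine-induced fragmentation of the endoperoxide at the less hindered bridgehead C–H gives the 4-substituted 5-hydroxybutenolide regioselectively.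

Step 6
Reactants: 8 4-{(R)-4-chloro-1-[(tert-butyldimethylsilyl)oxy]butyl}-5-hydroxyfuran-2(5H)-one
Product: 9 4-{(R)-4-chloro-1-[(tert-butyldimethylsilyl)oxy]butyl}furan-2(5H)-one
Conditions: NaBH4, EtOH, 0 °C; then 1 M HCl
Reagents that add atoms: none
Why: The pseudo-acid is reduced through its open aldehyde form and relactonises on acidification, giving the β-substituted butenolide (C=O = future C-3', CH2O = future C-1', β-carbon = C-7a').

Step 7
Reactants: 9 4-{(R)-4-chloro-1-[(tert-butyldimethylsilyl)oxy]butyl}furan-2(5H)-one; 10 1,1-diethoxyethene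
Product: 11 cis-fused 5-{(R)-4-chloro-1-[(tert-butyldimethylsilyl)oxy]butyl}-6,6-diethoxy-3-oxabicyclo[3.2.0]heptan-2-one (diastereomer shown in the list)
Conditions: hν (medium-pressure Hg lamp, quartz), 10 (10 equiv), Et2O, −20 °C; chromatographic separation of the two facial diastereomers
Reagents that add atoms: none
Why: Enone–alkene [2+2] photocycloaddition with head-to-tail regiochemistry (acetal carbon on the β-carbon) and an enforced cis ring fusion sets C-3a' and C-7a'; the two facial adducts are diastereomers because of the (R)-carbinol, so separating them secures the absolute configuration.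

Step 8
Reactants: 11 acetal photoadduct
Product: 12 5-{(R)-4-chloro-1-[(tert-butyldimethylsilyl)oxy]butyl}-3-oxabicyclo[3.2.0]heptane-2,6-dione
Conditions: p-TsOH·H2O (cat.), acetone/H2O, 40 °C
Reagents that add atoms: water O
Why: Acid-catalysed acetal hydrolysis unveils the cyclobutanone at C-6; the hindered secondary TBS ether and the lactone are stable.

Step 9
Reactants: 12 cyclobutanone
Product: 13 5-{(R)-4-chloro-1-[(tert-butyldimethylsilyl)oxy]butyl}-2-oxo-3-oxabicyclo[3.2.0]hept-6-en-6-yl trifluoromethanesulfonate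
Conditions: KN(SiMe3)2, THF, −78 °C; then PhNTf2, −78 to −20 °C
Reagents that add atoms: N-phenylbis(trifluoromethanesulfonimide) O=S(=O)(N(c1ccccc1)S(=O)(=O)C(F)(F)F)C(F)(F)F
Why: The ketone can enolise only towards C-7 (C-7a' is quaternary) and is more acidic than the lactone α-H, so O-triflation gives the C-6=C-7 cyclobutenyl triflate.

Step 10
Reactants: 13 cyclobutenyl triflate
Product: 14 5-{(R)-4-chloro-1-[(tert-butyldimethylsilyl)oxy]butyl}-2-oxo-3-oxabicyclo[3.2.0]hept-6-ene-6-carbaldehyde
Conditions: Pd(OAc)2 (5 mol %), dppp, CO (1 atm), Et3SiH, Et3N, DMF, 70 °C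
Reagents that add atoms: carbon monoxide [C-]#[O+]
Why: Pd-catalysed reductive carbonylation (formylation) of the alkenyl triflate installs C-5 as the aldehyde of a strained cyclobutene enal.

Step 11
Reactants: 14 cyclobutene carbaldehyde; 15 tert-butyl 3-oxobutanoate
Product: 17 tricyclic enone β-keto ester (ring A: C-3a ketone, C-4=C-5, C-7a–CO2t-Bu; H-6 and H-7 on the lactone face), via Michael adduct 16 (not isolated)
Conditions: KOt-Bu (0.1 equiv), THF, −20 °C to rt; then piperidine/AcOH (0.3 equiv each), PhMe, 4 Å MS, 60 °C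
Reagents that add atoms: none
Why: Intermolecular Michael addition of the acetoacetate to the strain-activated enal forms the C-7–C-7a bond on the convex face (anti to the lactone, next to H-3a'); C-6 equilibrates α to the aldehyde and only the cis isomer closes by intramolecular aldol condensation (Robinson-type [3+3] annulation), which sets C-6 and C-7.

Step 12
Reactants: 17 tricyclic enone β-keto ester (chloride)
Product: 18 the corresponding primary iodide
Conditions: NaI, acetone, reflux
Reagents that add atoms: sodium iodide [Na+].[I-]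
Why: Finkelstein exchange makes C-4' a good electrophile for the ring closure; all other functions are neutral to NaI.

Step 13
Reactants: 18 iodide
Product: 19 tetracyclic silyl ether (ring B closed; C-3a' quaternary)
Conditions: LiN(i-Pr)2 (2.2 equiv), THF/DMPU, −78 to 0 °C
Reagents that add atoms: none
Why: The first equivalent masks ring A as its β-keto ester enolate and the second forms the lactone enolate, which undergoes 6-exo-tet alkylation; the chain hangs from C-7a' on the carbocycle face and the lactone must stay cis-fused, so C-4' is forced onto the face of C-5 and C-7a and C-3a' is set.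

Step 14
Reactants: 19 tetracyclic silyl ether
Product: 20 saturated β-keto ester (C-4–C-5 reduced)
Conditions: H2 (1 atm), Pd/C, EtOAc, rt
Reagents that add atoms: none
Why: Catalytic hydrogenation of the enone C=C, done while no other alkene is present.

Step 15
Reactants: 20 saturated β-keto ester silyl ether
Product: 21 C-7' alcohol
Conditions: HF·pyridine, THF, 0 °C to rt
Reagents that add atoms: none
Why: Fluoride cleavage of the TBS ether under mildly acidic conditions that leave the tert-butyl ester and lactone untouched.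

Step 16
Reactants: 21 C-7' alcohol
Product: 22 C-7' ketone
Conditions: Dess–Martin periodinane, NaHCO3, CH2Cl2, rt
Reagents that add atoms: none
Why: Mild oxidation of the secondary alcohol; the auxiliary stereocentre is removed and the ketone can enolise only towards C-6'.

Step 17
Reactants: 22 C-7' ketone
Product: 23 ring B enol triflate (C-7'(OTf)=C-6')
Conditions: KN(SiMe3)2 (2.1 equiv), THF, −78 °C; then PhNTf2 (1.05 equiv), −78 to −20 °C
Reagents that add atoms: N-phenylbis(trifluoromethanesulfonimide) O=S(=O)(N(c1ccccc1)S(=O)(=O)C(F)(F)F)C(F)(F)F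
Why: After the β-keto ester is deprotonated, the second equivalent forms the kinetic ketone enolate, and this more basic enolate is the one triflated by a single equivalent of PhNTf2.

Step 18
Reactants: 23 ring B enol triflate
Product: 24 ring B alkene (C-6'=C-7') β-keto ester
Conditions: Pd(OAc)2 (5 mol %), PPh3, HCO2H, Bu3N, DMF, 60 °C
Reagents that add atoms: none
Why: Pd-catalysed formate reduction of the alkenyl triflate gives the C-6'=C-7' alkene regiospecifically without any cationic intermediate next to the cyclobutane.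

Step 19
Reactants: 24 ring B alkene β-keto ester
Product: 25 ring A enol triflate (C-3a(OTf)=C-7a–CO2t-Bu)
Conditions: NaH, THF, 0 °C; then PhNTf2, rt
Reagents that add atoms: N-phenylbis(trifluoromethanesulfonimide) O=S(=O)(N(c1ccccc1)S(=O)(=O)C(F)(F)F)C(F)(F)F
Why: O-triflation of the β-keto ester enolate fixes the tetrasubstituted C-3a=C-7a double bond of the butenolide half.

Step 20
Reactants: 25 ring A enol triflate; 26 pent-1-yne
Product: 27 enyne ester lactone (C-3a–C≡C–Pr)
Conditions: Pd(PPh3)2Cl2 (5 mol %), CuI (10 mol %), Et3N, DMF, rt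
Reagents that add atoms: none
Why: Sonogashira coupling of the activated β-triflyloxy enoate brings in C-3 and C-8 to C-11.

Step 21
Reactants: 27 enyne ester lactone
Product: 28 lactol (C-3' hemiacetal, anomers)
Conditions: i-Bu2AlH (1.3 equiv), PhMe, −78 °C
Reagents that add atoms: none
Why: Low-temperature hydride reduction stops at the lactol, and the γ-lactone reacts much faster than the hindered, conjugated tert-butyl ester.

Step 22
Reactants: 28 lactol
Product: 29 alkynol (C-3a'–C≡CH and C-1'H2OH, cis on the cyclobutane)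
Conditions: dimethyl (1-diazo-2-oxopropyl)phosphonate, K2CO3, MeOH, 0 °C to rt
Reagents that add atoms: dimethyl (1-diazo-2-oxopropyl)phosphonate COP(=O)(OC)C(=[N+]=[N-])C(C)=O
Why: Ohira–Bestmann homologation of the open hydroxy aldehyde turns C-3' into a terminal alkyne (C-8' comes from the reagent); the aldehyde carbon has no α-hydrogen, so nothing can epimerise.

Step 23
Reactants: 29 alkynol
Product: 30 alkynal (C-1' aldehyde)
Conditions: Dess–Martin periodinane, NaHCO3, CH2Cl2, rt
Reagents that add atoms: none
Why: Mild oxidation to a non-enolisable aldehyde, so that only one carboxylic acid is present during the Ag step.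

Step 24
Reactants: 30 alkynal
Product: 31 enynoic acid (C-1 acid free)
Conditions: CF3CO2H/CH2Cl2 (1:4), 0 °C to rt
Reagents that add atoms: none
Why: Acidolysis of the tert-butyl ester (loss of isobutene), carried out before any acid-labile enol lactone exists.

Step 25
Reactants: 31 enynoic acid
Product: 32 (Z)-butylidene butenolide aldehyde
Conditions: AgNO3 (10 mol %), acetone, rt, dark
Reagents that add atoms: none
Why: Ag-catalysed 5-exo-dig lactonisation of the (Z)-2-en-4-ynoic acid proceeds by anti oxy-metalation and protodemetalation, so propyl ends cis to the ring oxygen ((Z)-C-3=C-8).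

Step 26
Reactants: 32 butenolide aldehyde
Product: 33 butenolide acid (C-1' carboxylic acid)
Conditions: NaClO2, NaH2PO4, 2-methylbut-2-ene, t-BuOH/H2O, 0 °C
Reagents that add atoms: sodium chlorite [Na+].[O-]Cl=O
Why: Pinnick oxidation of the aldehyde under buffered conditions, with the scavenger protecting the alkenes from hypochlorite.

Step 27
Reactants: 33 butenolide acid
Product: 34 (E)-iodomethylene lactone
Conditions: N-iodosuccinimide (1.2 equiv), NaHCO3 (0.2 equiv), CH2Cl2, 0 °C, dark
Reagents that add atoms: N-iodosuccinimide O=C1CCC(=O)N1I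
Why: Iodolactonisation of the cis-held alkynoic acid (5-exo-dig) is an anti addition, so iodine ends trans to the ring oxygen ((E)-iodo enol lactone).

Step 28
Reactants: 34 (E)-iodomethylene lactone
Product: 35 target (CNP0371639.1)
Conditions: n-PrZnBr (3 equiv), Pd(PPh3)4 (5 mol %), THF, rt
Reagents that add atoms: propylzinc bromide CCC[Zn]Br
Why: Negishi coupling replaces iodine by propyl with retention of the alkene geometry, giving the (E)-butylidene lactone in the last, neutral step.

## Compound list

1 | furan-3-carbaldehyde | O=Cc1ccoc1 | starting material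
2 | (R)-1-(furan-3-yl)but-3-en-1-ol | C=CC[C@@H](O)c1ccoc1 | intermediate
3 | (R)-tert-butyl{[1-(furan-3-yl)but-3-en-1-yl]oxy}dimethylsilane | C=CC[C@@H](O[Si](C)(C)C(C)(C)C)c1ccoc1 | intermediate
4 | 9-[(R)-4-(TBSO)-4-(furan-3-yl)butyl]-9-borabicyclo[3.3.1]nonane | C(CC[C@@H](O[Si](C)(C)C(C)(C)C)c1ccoc1)B1C2CCCC1CCC2 | intermediate
5 | (R)-4-[(tert-butyldimethylsilyl)oxy]-4-(furan-3-yl)butan-1-ol | OCCC[C@@H](O[Si](C)(C)C(C)(C)C)c1ccoc1 | intermediate
6 | (R)-tert-butyl{[4-chloro-1-(furan-3-yl)butyl]oxy}dimethylsilane | ClCCC[C@@H](O[Si](C)(C)C(C)(C)C)c1ccoc1 | intermediate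
7 | furan endoperoxide (2,3,7-trioxabicyclo[2.2.1]hept-5-ene with the side chain on C-5) | ClCCC[C@@H](O[Si](C)(C)C(C)(C)C)C1=CC2OOC1O2 | intermediate
8 | 4-{(R)-4-chloro-1-(TBSO)butyl}-5-hydroxyfuran-2(5H)-one (C-5 epimers) | ClCCC[C@@H](O[Si](C)(C)C(C)(C)C)C1=CC(=O)OC1O | intermediate
9 | 4-{(R)-4-chloro-1-(TBSO)butyl}furan-2(5H)-one | ClCCC[C@@H](O[Si](C)(C)C(C)(C)C)C1=CC(=O)OC1 | intermediate
10 | 1,1-diethoxyethene | C=C(OCC)OCC | starting material
11 | cis-fused 5-{(R)-4-chloro-1-(TBSO)butyl}-6,6-diethoxy-3-oxabicyclo[3.2.0]heptan-2-one (lactone up, side chain down) | ClCCC[C@@H](O[Si](C)(C)C(C)(C)C)[C@]12COC(=O)[C@H]1CC2(OCC)OCC | intermediate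
12 | corresponding 3-oxabicyclo[3.2.0]heptane-2,6-dione | ClCCC[C@@H](O[Si](C)(C)C(C)(C)C)[C@]12COC(=O)[C@H]1CC2=O | intermediate
13 | 2-oxo-3-oxabicyclo[3.2.0]hept-6-en-6-yl triflate carrying the side chain at C-5 | ClCCC[C@@H](O[Si](C)(C)C(C)(C)C)[C@]12COC(=O)[C@H]1C=C2OS(=O)(=O)C(F)(F)F | intermediate
14 | 2-oxo-3-oxabicyclo[3.2.0]hept-6-ene-6-carbaldehyde carrying the side chain at C-5 | ClCCC[C@@H](O[Si](C)(C)C(C)(C)C)[C@]12COC(=O)[C@H]1C=C2C=O | intermediate
15 | tert-butyl 3-oxobutanoate | CC(=O)CC(=O)OC(C)(C)C | starting material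
16 | Michael adduct (C-7 carries CH(COCH3)CO2t-Bu on the carbocycle face; C-6 aldehyde, epimers at C-6 and C-7a) | ClCCC[C@@H](O[Si](C)(C)C(C)(C)C)[C@]12COC(=O)[C@H]1[C@H](C(C(C)=O)C(=O)OC(C)(C)C)C2C=O | intermediate
17 | tricyclic enone β-keto ester, chloride (γ-lactone/cyclobutane/cyclohexenone; H-6, H-7 on the lactone face; C-7a enolisable) | ClCCC[C@@H](O[Si](C)(C)C(C)(C)C)[C@]12COC(=O)[C@H]1[C@@H]3C(C(=O)OC(C)(C)C)C(=O)C=C[C@H]23 | intermediate
18 | tricyclic enone β-keto ester, iodide | ICCC[C@@H](O[Si](C)(C)C(C)(C)C)[C@]12COC(=O)[C@H]1[C@@H]3C(C(=O)OC(C)(C)C)C(=O)C=C[C@H]23 | intermediate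
19 | tetracyclic enone β-keto ester with ring B closed and C-7' OTBS (rings A and B on the same cyclobutane face, lactone on the other) | CC(C)(C)[Si](C)(C)O[C@@H]1CCC[C@]2(C(=O)OC3)[C@@H]4C(C(=O)OC(C)(C)C)C(=O)C=C[C@@H]4[C@]123 | intermediate
20 | saturated β-keto ester, C-7' OTBS | CC(C)(C)[Si](C)(C)O[C@@H]1CCC[C@]2(C(=O)OC3)[C@@H]4C(C(=O)OC(C)(C)C)C(=O)CC[C@@H]4[C@]123 | intermediate
21 | saturated β-keto ester, C-7' alcohol | O[C@@H]1CCC[C@]2(C(=O)OC3)[C@@H]4C(C(=O)OC(C)(C)C)C(=O)CC[C@@H]4[C@]123 | intermediate
22 | saturated β-keto ester, C-7' ketone | O=C1CCC[C@]2(C(=O)OC3)[C@@H]4C(C(=O)OC(C)(C)C)C(=O)CC[C@@H]4[C@]123 | intermediate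
23 | ring B enol triflate (C-7'(OTf)=C-6') | FC(F)(F)S(=O)(=O)OC1=CCC[C@]2(C(=O)OC3)[C@@H]4C(C(=O)OC(C)(C)C)C(=O)CC[C@@H]4[C@]123 | intermediate
24 | ring B alkene (C-6'=C-7') β-keto ester | C1=CCC[C@]2(C(=O)OC3)[C@@H]4C(C(=O)OC(C)(C)C)C(=O)CC[C@@H]4[C@]123 | intermediate
25 | ring A enol triflate (C-3a(OTf)=C-7a–CO2t-Bu) | C1=CCC[C@]2(C(=O)OC3)[C@@H]4C(C(=O)OC(C)(C)C)=C(OS(=O)(=O)C(F)(F)F)CC[C@@H]4[C@]123 | intermediate
26 | pent-1-yne | CCCC#C | starting material
27 | enyne tert-butyl ester γ-lactone | C1=CCC[C@]2(C(=O)OC3)[C@@H]4C(C(=O)OC(C)(C)C)=C(C#CCCC)CC[C@@H]4[C@]123 | intermediate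
28 | lactol (C-3' hemiacetal, anomers) | C1=CCC[C@]2(C(O)OC3)[C@@H]4C(C(=O)OC(C)(C)C)=C(C#CCCC)CC[C@@H]4[C@]123 | intermediate
29 | alkynol: C-3a' ethynyl and C-7a' hydroxymethyl cis on the lactone face; ring A enyne tert-butyl ester | C1=CCC[C@]2(C#C)[C@@H]3C(C(=O)OC(C)(C)C)=C(C#CCCC)CC[C@@H]3[C@]12CO | intermediate
30 | alkynal (C-1' aldehyde) | C1=CCC[C@]2(C#C)[C@@H]3C(C(=O)OC(C)(C)C)=C(C#CCCC)CC[C@@H]3[C@]12C=O | intermediate
31 | enynoic acid (C-1 CO2H, C-1' aldehyde) | C1=CCC[C@]2(C#C)[C@@H]3C(C(=O)O)=C(C#CCCC)CC[C@@H]3[C@]12C=O | intermediate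
32 | (Z)-butylidene butenolide with C-3a' ethynyl and C-7a' formyl | C1=CCC[C@]2(C#C)[C@@H]3C4=C(CC[C@@H]3[C@]12C=O)/C(=C/CCC)OC4=O | intermediate
33 | (Z)-butylidene butenolide with C-3a' ethynyl and C-7a' carboxylic acid | C1=CCC[C@]2(C#C)[C@@H]3C4=C(CC[C@@H]3[C@]12C(=O)O)/C(=C/CCC)OC4=O | intermediate
34 | (E)-iodomethylene lactone (I trans to the ring oxygen), (Z)-butylidene butenolide | C1=CCC[C@]25[C@@H]3C4=C(CC[C@@H]3[C@]12C(=O)O/C5=C/I)/C(=C/CCC)OC4=O | intermediate
35 | CNP0371639.1 | CCC/C=C1\OC(=O)C2=C1CC[C@H]1[C@@H]2[C@@]23CCC=C[C@@]12C(=O)O/C3=C/CCC | target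

## Summary and risks

Total step count: 28. Longest linear sequence: 28 steps (from 1; 10, 15 and 26 are bought).

Three steps most likely to fail:

Step 11 (Michael/aldol annulation). The enal may undergo 1,2-addition or Knoevenagel chemistry, or the aldol closure may stall; the wrong facial adduct would be removed by chromatography.

Step 17 (selective enol triflation of the C-7' ketone beside the β-keto ester). Triflation could occur at the β-keto ester instead, or at both sites. Fallback: starting from alcohol 21, MsCl/Et3N in CH2Cl2 at 0 °C gives mesylate F1; E2 elimination with DBU in PhMe at 100 °C (only C-6' carries β-hydrogens) returns to the route at 24. This replaces the ketone/enol triflate/reduction sequence by a sulfonate elimination.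

Step 27 (iodolactonisation). The ring B alkene is β,γ to the same acid and might compete with the alkyne for the iodonium. Fallback: starting from acid 33, a PdCl2(PhCN)2-catalysed anti oxypalladation of the alkyne with allyl chloride and Li2CO3 in THF forms the C-8' carbon bond directly and gives (E)-but-3-enylidene lactone F2, with no vinyl iodide. Chemoselective diimide reduction of the terminal vinyl group (2-nitrobenzenesulfonohydrazide, Et3N, CH2Cl2, rt) returns to the route at 35.

Further compounds
F1 | step 17 | C-7' mesylate of 21 | CS(=O)(=O)O[C@@H]1CCC[C@]2(C(=O)OC3)[C@@H]4C(C(=O)OC(C)(C)C)C(=O)CC[C@@H]4[C@]123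
F2 | step 27 | (E)-but-3-enylidene lactone, (Z)-butylidene butenolide | C1=CCC[C@]25[C@@H]3C4=C(CC[C@@H]3[C@]12C(=O)O/C5=C/CC=C)/C(=C/CCC)OC4=O
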